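**Plan**

- Cuts: C1=CH2 back to a C1 ketone; C9–Cl back to a temporary C1–O–C9 ether bridge; C10–Br and C4–Br/C3–OH back to alkenes; C9–CH3 back to an enol triflate; and the ring A bond C5–C6 by a retro-1,2-shift, which shrinks ring A to a cyclopentanol hung on C6 and lets ring B be a phenol.
- Enabling feature: the spiro atom C6 is para to C9 in ring B and next to C1 in ring A. An oxidised phenol places a cation on C6; a carbinol at C1 supplies the migrating CMe2 carbon C5 and becomes the C1 carbonyl.
- Forward order: arylcyclopentanol (ring B as arene, five-membered ring C1–C5) → ring A (six-membered) and a dienone ring B in one step → ring B desymmetrised and methylated → C3=C4 alkene and C1 alcohol in ring A → ether ring C1–O–C9 with C10–Br → ring A bromohydrin → bridge opened to C9–Cl → methylidene.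
- Stereochemistry: C6 from a chiral CuH catalyst (Cu(OAc)2/DTBM-SEGPHOS/silane; desymmetrisation of the dienone); a temporary C1 carbinol from a CBS reduction. C1–O then delivers oxygen to C9 anti to Br (sets C10, and C9 after retentive exchange for Cl) and fixes the chair of ring A, so C4–Br settles equatorial and hydride makes C3–OH axial, cis to it.

Key step: step 2

Remark on numbering: all spiro compounds carry the locants of the spiro[5.5]undecane core of the target (C1 methylidene carbon, C5 gem-dimethyl carbon, C6 spiro atom, C9 chloro carbon, C10 bromo carbon; ring A = C1–C6, ring B = C6–C11).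
The DTBM-SEGPHOS enantiomer whose copper hydride reduces the C7=C8 arm is the one used in step 3.

**Route**

Step 1
Reactants: 1 (4-bromophenoxy)(tert-butyl)dimethylsilane; 2 2,2-dimethylcyclopentan-1-one
Product: 5 (±)-4-(1-hydroxy-2,2-dimethylcyclopentyl)phenol, via aryllithium 3 (not isolated), via lithium alkoxide 4 (not isolated)
Conditions: n-BuLi, THF, −78 °C; add 2, −78 → 0 °C; then Bu4NF, 0 °C; H2O work-up
Reagents that add atoms: none
Why: Bromine–lithium exchange gives an aryllithium that adds 1,2 to the hindered ketone (organolithium addition) and fluoride then removes the silyl group; the carbinol carbon forms as a racemate, which does not matter because it becomes a carbonyl carbon in step 2.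

Step 2
Reactants: 5 (±)-4-(1-hydroxy-2,2-dimethylcyclopentyl)phenol
Product: 6 5,5-dimethylspiro[5.5]undeca-7,10-diene-1,9-dione
Conditions: PhI(OAc)2 (1.1 equiv), (CF3)2CHOH, 0 °C
Reagents that add atoms: none
Why: Oxidation of the phenol by PhI(OAc)2 (trivalent iodine) in the ionising, non-nucleophilic solvent gives a phenoxenium-type cation with its charge on the para carbon C6; the C1–C5 bond of the carbinol then shifts to C6 while C1–OH becomes the C1 ketone, so the cyclopentanol grows into the six-membered ring A. The closest known reaction type is the oxidative dearomatisation/Wagner–Meerwein (semipinacol) shift of para-(1-hydroxyalkyl)phenols, which includes ring enlargement of 1-arylcycloalkanols. Ring A is closed by this 1,2-shift (ring enlargement by the ipso carbon, not an exo or endo cyclisation), and ring B is the former arene, now a 2,5-cyclohexadienone. No lasting stereocenter is made: the two vinyl arms on C6 are identical, so C6 is prochiral, and the racemic carbinol center C1 is destroyed. The step needs migration of the quaternary C5 in preference to the methylene C2, and a shift in preference to capture of the cation or fragmentation. The higher migratory aptitude of the more substituted carbon, the oxocarbenium character that C1 gains, and the low nucleophilicity of the solvent should secure this, and the vicinal quaternary pair C5–C6 is formed in the same event.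

Step 3
Reactants: 6 5,5-dimethylspiro[5.5]undeca-7,10-diene-1,9-dione
Product: 7 (6S)-5,5-dimethylspiro[5.5]undec-10-ene-1,9-dione
Conditions: Cu(OAc)2 (5 mol %), DTBM-SEGPHOS (5.5 mol %, enantiomer giving the (6S)-enone), (MeO)2MeSiH (1.1 equiv), t-BuOH (1.1 equiv), toluene, −40 °C
Reagents that add atoms: none
Why: A ligated monovalent copper hydride adds hydride to C7 of one of the two enantiotopic enone arms of the 4,4-disubstituted cyclohexadienone (catalyst-controlled desymmetrising conjugate reduction) and t-BuOH protonates the copper enolate, so C6 becomes a stereocenter under control of the ligand, which reads the difference between the C1 carbonyl and the C5 gem-dimethyl group; one equivalent of silane and the low temperature hold back a second reduction and the isolated ketone.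

Step 4
Reactants: 7 (6S)-5,5-dimethylspiro[5.5]undec-10-ene-1,9-dione
Product: 9 (6S)-5,5-dimethyl-1-oxospiro[5.5]undec-9-en-9-yl trifluoromethanesulfonate, via silyl enol ether 8 (not isolated)
Conditions: RhCl(PPh3)3 (1 mol %), Et3SiH, toluene, 50 °C; then CsF, PhNTf2, DME, rt
Reagents that add atoms: N-phenylbis(trifluoromethanesulfonimide) O=S(=O)(N(c1ccccc1)S(=O)(=O)C(F)(F)F)C(F)(F)F
Why: Rh-catalysed 1,4-hydrosilylation puts hydrogen on C11 and gives only the C9=C10 silyl enol ether, which fluoride turns into the enolate that PhNTf2 traps on oxygen (regiospecific enol triflate formation); the alkene position, and with it the configuration at C6, stays fixed, and the hindered C1 ketone is neither hydrosilylated nor enolised under these conditions.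

Step 5
Reactants: 9 (6S)-5,5-dimethyl-1-oxospiro[5.5]undec-9-en-9-yl trifluoromethanesulfonate
Product: 10 (6S)-5,5,9-trimethylspiro[5.5]undec-9-en-1-one
Conditions: MeZnCl (1.5 equiv), Pd(PPh3)4 (5 mol %), THF, 50 °C
Reagents that add atoms: methylzinc chloride C[Zn]Cl
Why: Negishi coupling of the enol triflate by zerovalent palladium replaces OTf by methyl without moving the C9=C10 bond, and the organozinc does not add to the hindered ketone.

Step 6
Reactants: 10 (6S)-5,5,9-trimethylspiro[5.5]undec-9-en-1-one
Product: 11 (6S)-5,5,9-trimethylspiro[5.5]undeca-2,9-dien-1-one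
Conditions: IBX (2.5 equiv), DMSO, 70 °C
Reagents that add atoms: none
Why: IBX dehydrogenation of a ketone through its enol: the C1 ketone has hydrogen only on C2 (C6 is quaternary), so the C2=C3 enone is the only possible product and the trisubstituted alkene of ring B is not touched.

Step 7
Reactants: 11 (6S)-5,5,9-trimethylspiro[5.5]undeca-2,9-dien-1-one
Product: 13 (6S)-5,5,9-trimethylspiro[5.5]undeca-3,9-dien-1-one, via potassium dienolate 12 (not isolated)
Conditions: KN(SiMe3)2, THF, −78 → −20 °C; then AcOH, −78 °C
Reagents that add atoms: none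
Why: The enone has acidic hydrogen only at the gamma carbon C4, so the amide base gives the extended dienolate, and its kinetic protonation at the alpha carbon C2 moves the double bond out of conjugation to C3=C4 (deconjugation through a dienolate); the product is used at once because acid or base would take it back.

Step 8
Reactants: 13 (6S)-5,5,9-trimethylspiro[5.5]undeca-3,9-dien-1-one
Product: 14 (1S,6S)-5,5,9-trimethylspiro[5.5]undeca-3,9-dien-1-ol
Conditions: (R)-2-methyl-CBS-oxazaborolidine (15 mol %), catecholborane, toluene, −78 → −40 °C; H2O work-up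
Reagents that add atoms: none
Why: Corey–Bakshi–Shibata reduction: the catalyst tells the quaternary C6 flank (large) from the C2 methylene flank (small), and the (R)-catalyst should give the (1S)-alcohol irrespective of the remote ring B; catecholborane at low temperature neither hydroborates the alkenes nor isomerises the deconjugated enone.

Step 9
Reactants: 14 (1S,6S)-5,5,9-trimethylspiro[5.5]undeca-3,9-dien-1-ol
Product: 16 (1S,3S,4S,6S,9R,10R)-4,10-dibromo-1,9-epoxy-5,5,9-trimethylspiro[5.5]undecan-3-ol, via bromo ether 15 (not isolated)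
Conditions: NBS (1.05 equiv), CH2Cl2, 0 °C; then NBS (1.2 equiv), THF/H2O, 0 °C → rt
Reagents that add atoms: N-bromosuccinimide O=C1CCC(=O)N1Br; water O
Why: Bromoetherification then bromohydrin formation: the C1 hydroxyl, held on the axial C1 of ring B, opens the bromonium ion of the trisubstituted ring B alkene at the tertiary C9 from its own face (2-oxabicyclo[2.2.2]octane), which puts Br on C10 anti to oxygen, that is on the face of C6 that carries C5, and sets C9 and C10; the second portion of NBS in water then gives the ring A bromohydrin with water at C3 because C4 is neopentyl, and the configuration at C3 and C4 at this stage is provisional (trans-diaxial isomer shown).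

Step 10
Reactants: 16 (1S,3S,4S,6S,9R,10R)-4,10-dibromo-1,9-epoxy-5,5,9-trimethylspiro[5.5]undecan-3-ol
Product: 18 (1S,4R,6S,9R,10R)-4,10-dibromo-1,9-epoxy-5,5,9-trimethylspiro[5.5]undecan-3-one, via axial bromoketone 17 (not isolated)
Conditions: Dess–Martin periodinane, CH2Cl2, rt; then C5H5N·HBr (10 mol %), CH2Cl2, rt
Reagents that add atoms: none
Why: Dess–Martin oxidation gives the alpha-bromoketone and acid-catalysed enolisation equilibrates C4: the (1S)-C1–O bond is equatorial on ring A (the bridge and the axial methyl on C5 allow no other chair), so C7 is axial and an axial bromine on C4 would clash with it, and the bromine should settle equatorial, cis to C11, which is the (4R) configuration of the target (thermodynamic control).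

Step 11
Reactants: 18 (1S,4R,6S,9R,10R)-4,10-dibromo-1,9-epoxy-5,5,9-trimethylspiro[5.5]undecan-3-one
Product: 20 (1S,3S,4R,6S,9R,10R)-4,10-dibromo-1,9-epoxy-5,5,9-trimethylspiro[5.5]undecan-3-yl acetate, via aluminium alkoxide 19 (not isolated)
Conditions: i-Bu2AlH, CH2Cl2, −78 °C; then Ac2O, pyridine, DMAP (cat.), −78 → 0 °C; H2O work-up
Reagents that add atoms: acetic anhydride CC(=O)OC(C)=O
Why: Hydride adds to the alpha-bromoketone from the equatorial side, because the axial side of C3 is blocked by the axial methyl on C5, and gives the axial alkoxide cis to the equatorial bromine (sets C3), and the aluminium alkoxide is acetylated in the same flask (reductive acetylation) to protect this alcohol for steps 13 and 14.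

Step 12
Reactants: 20 (1S,3S,4R,6S,9R,10R)-4,10-dibromo-1,9-epoxy-5,5,9-trimethylspiro[5.5]undecan-3-yl acetate
Product: 21 (1S,3S,4R,6S,9R,10R)-4,10-dibromo-9-chloro-1-hydroxy-5,5,9-trimethylspiro[5.5]undecan-3-yl acetate
Conditions: BCl3 (1.5 equiv), CH2Cl2, −78 → −20 °C; H2O work-up
Reagents that add atoms: boron trichloride ClB(Cl)Cl
Why: Lewis acid cleavage of an ether at its tertiary carbon: BCl3 binds the bridge oxygen, the C9–O bond ionises with help from the trans bromine on C10 (neighbouring-group participation through a bromonium ion), and chloride from the boron ate complex on the departing oxygen opens it at the tertiary C9 from the face that oxygen leaves, so Cl replaces O with retention and stays trans to Br while the secondary C1–O bond survives.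

Step 13
Reactants: 21 (1S,3S,4R,6S,9R,10R)-4,10-dibromo-9-chloro-1-hydroxy-5,5,9-trimethylspiro[5.5]undecan-3-yl acetate
Product: 22 (3S,4R,6S,9R,10R)-4,10-dibromo-9-chloro-5,5,9-trimethyl-1-oxospiro[5.5]undecan-3-yl acetate
Conditions: Dess–Martin periodinane, CH2Cl2, rt
Reagents that add atoms: none
Why: Dess–Martin oxidation of the only free alcohol gives the C1 ketone under neutral conditions that do not eliminate the beta-acetoxy group or the halides.

Step 14
Reactants: 22 (3S,4R,6S,9R,10R)-4,10-dibromo-9-chloro-5,5,9-trimethyl-1-oxospiro[5.5]undecan-3-yl acetate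
Product: 23 (3S,4R,6R,9R,10R)-4,10-dibromo-9-chloro-5,5,9-trimethyl-1-methylidenespiro[5.5]undecan-3-yl acetate
Conditions: Cp2Ti(μ-Cl)(μ-CH2)AlMe2 (1.2 equiv), pyridine (cat.), THF/toluene, −40 → 0 °C
Reagents that add atoms: Cp2Ti(μ-Cl)(μ-CH2)AlMe2 (Tebbe reagent) C[Al-]1(C)C[Ti]([Cl+]1)(C1C=CC=C1)C1C=CC=C1
Why: Tebbe olefination: the titanium methylidene released from the Ti–CH2–Al–Cl four-membered ring converts the hindered, alpha-quaternary ketone into the exocyclic alkene without base, reacts with a ketone faster than with the acetate at low temperature, and leaves the alkyl halides alone.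

Step 15
Reactants: 23 (3S,4R,6R,9R,10R)-4,10-dibromo-9-chloro-5,5,9-trimethyl-1-methylidenespiro[5.5]undecan-3-yl acetate
Product: 24 (3S,4R,6R,9R,10R)-4,10-dibromo-9-chloro-5,5,9-trimethyl-1-methylidenespiro[5.5]undecan-3-ol
Conditions: K2CO3 (cat.), MeOH, 0 °C
Reagents that add atoms: none
Why: Base-catalysed transesterification frees the C3 alcohol; the cis bromohydrin cannot close to an epoxide and the equatorial halides have no antiperiplanar hydrogen for elimination.

**Compound list**

1 | (4-bromophenoxy)(tert-butyl)dimethylsilane | CC(C)(C)[Si](C)(C)Oc1ccc(Br)cc1 | starting material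
2 | 2,2-dimethylcyclopentan-1-one | CC1(C)CCCC1=O | starting material
3 | {4-[(tert-butyldimethylsilyl)oxy]phenyl}lithium | [Li]c1ccc(O[Si](C)(C)C(C)(C)C)cc1 | intermediate (not isolated)
4 | lithium (±)-1-{4-[(tert-butyldimethylsilyl)oxy]phenyl}-2,2-dimethylcyclopentan-1-olate | [Li]OC1(CCCC1(C)C)c1ccc(O[Si](C)(C)C(C)(C)C)cc1 | intermediate (not isolated)
5 | (±)-4-(1-hydroxy-2,2-dimethylcyclopentyl)phenol | CC1(C)CCCC1(O)c1ccc(O)cc1 | intermediate
6 | 5,5-dimethylspiro[5.5]undeca-7,10-diene-1,9-dione | O=C1CCCC(C)(C)C12C=CC(=O)C=C2 | intermediate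
7 | (6S)-5,5-dimethylspiro[5.5]undec-10-ene-1,9-dione | O=C1CCCC(C)(C)[C@@]12CCC(=O)C=C2 | intermediate
8 | (6S)-5,5-dimethyl-9-[(triethylsilyl)oxy]spiro[5.5]undec-9-en-1-one | O=C1CCCC(C)(C)[C@@]12CCC(O[Si](CC)(CC)CC)=CC2 | intermediate (not isolated)
9 | (6S)-5,5-dimethyl-1-oxospiro[5.5]undec-9-en-9-yl trifluoromethanesulfonate | O=C1CCCC(C)(C)[C@@]12CCC(OS(=O)(=O)C(F)(F)F)=CC2 | intermediate
10 | (6S)-5,5,9-trimethylspiro[5.5]undec-9-en-1-one | O=C1CCCC(C)(C)[C@@]12CCC(C)=CC2 | intermediate
11 | (6S)-5,5,9-trimethylspiro[5.5]undeca-2,9-dien-1-one | O=C1C=CCC(C)(C)[C@@]12CCC(C)=CC2 | intermediate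
12 | potassium (6S)-5,5,9-trimethylspiro[5.5]undeca-1,3,9-trien-1-olate | [K+].[O-]C1=CC=CC(C)(C)[C@@]12CCC(C)=CC2 | intermediate (not isolated)
13 | (6S)-5,5,9-trimethylspiro[5.5]undeca-3,9-dien-1-one | O=C1CC=CC(C)(C)[C@@]12CCC(C)=CC2 | intermediate
14 | (1S,6S)-5,5,9-trimethylspiro[5.5]undeca-3,9-dien-1-ol | O[C@H]1CC=CC(C)(C)[C@@]12CCC(C)=CC2 | intermediate
15 | (1S,6S,9R,10R)-10-bromo-1,9-epoxy-5,5,9-trimethylspiro[5.5]undec-3-ene | O3[C@H]1CC=CC(C)(C)[C@@]12CC[C@]3(C)[C@H](Br)C2 | intermediate (not isolated)
16 | (1S,3S,4S,6S,9R,10R)-4,10-dibromo-1,9-epoxy-5,5,9-trimethylspiro[5.5]undecan-3-ol | O3[C@H]1C[C@H](O)[C@@H](Br)C(C)(C)[C@@]12CC[C@]3(C)[C@H](Br)C2 | intermediate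
17 | (1S,4S,6S,9R,10R)-4,10-dibromo-1,9-epoxy-5,5,9-trimethylspiro[5.5]undecan-3-one | O3[C@H]1CC(=O)[C@@H](Br)C(C)(C)[C@@]12CC[C@]3(C)[C@H](Br)C2 | intermediate (not isolated)
18 | (1S,4R,6S,9R,10R)-4,10-dibromo-1,9-epoxy-5,5,9-trimethylspiro[5.5]undecan-3-one | O3[C@H]1CC(=O)[C@H](Br)C(C)(C)[C@@]12CC[C@]3(C)[C@H](Br)C2 | intermediate
19 | diisobutylaluminium (1S,3S,4R,6S,9R,10R)-4,10-dibromo-1,9-epoxy-5,5,9-trimethylspiro[5.5]undecan-3-olate | O3[C@H]1C[C@H](O[Al](CC(C)C)CC(C)C)[C@H](Br)C(C)(C)[C@@]12CC[C@]3(C)[C@H](Br)C2 | intermediate (not isolated)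
20 | (1S,3S,4R,6S,9R,10R)-4,10-dibromo-1,9-epoxy-5,5,9-trimethylspiro[5.5]undecan-3-yl acetate | O3[C@H]1C[C@H](OC(C)=O)[C@H](Br)C(C)(C)[C@@]12CC[C@]3(C)[C@H](Br)C2 | intermediate
21 | (1S,3S,4R,6S,9R,10R)-4,10-dibromo-9-chloro-1-hydroxy-5,5,9-trimethylspiro[5.5]undecan-3-yl acetate | O[C@H]1C[C@H](OC(C)=O)[C@H](Br)C(C)(C)[C@@]12CC[C@@](C)(Cl)[C@H](Br)C2 | intermediate
22 | (3S,4R,6S,9R,10R)-4,10-dibromo-9-chloro-5,5,9-trimethyl-1-oxospiro[5.5]undecan-3-yl acetate | O=C1C[C@H](OC(C)=O)[C@H](Br)C(C)(C)[C@@]12CC[C@@](C)(Cl)[C@H](Br)C2 | intermediate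
23 | (3S,4R,6R,9R,10R)-4,10-dibromo-9-chloro-5,5,9-trimethyl-1-methylidenespiro[5.5]undecan-3-yl acetate | C=C1C[C@H](OC(C)=O)[C@H](Br)C(C)(C)[C@@]12CC[C@@](C)(Cl)[C@H](Br)C2 | intermediate
24 | (3S,4R,6R,9R,10R)-4,10-dibromo-9-chloro-5,5,9-trimethyl-1-methylidenespiro[5.5]undecan-3-ol | C=C1C[C@H](O)[C@H](Br)C(C)(C)[C@@]12CC[C@@](C)(Cl)[C@H](Br)C2 | target

Total step count: 15. Longest linear sequence: 15 steps (from 1 or 2).

**Steps most likely to fail**

Step 12. After ionisation at C9 the bromonium ion may hand its bromine to chloride (alkene formation and unselective re-addition), be opened at C10, or lose a proton, so that chlorine enters without the stereochemical memory of the bridge. The fallback sets out from 20. The ether C1–H is oxidised with RuCl3 (cat.)/NaIO4 (CCl4/MeCN/H2O) to a hemiketal, which collapses to (3S,4R,6S,9R,10R)-4,10-dibromo-9-hydroxy-5,5,9-trimethyl-1-oxospiro[5.5]undecan-3-yl acetate F1. This tertiary trans-beta-bromo alcohol is then treated with SOCl2 (CH2Cl2, 0 °C); its chlorosulfite should collapse by internal return, helped by the neighbouring bromine, with retention at C9. This gives 22, where the route is rejoined, and step 13 is no longer needed.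

Step 3. The catalyst may not tell the two enone arms apart well enough, or reduction may run on to the symmetric saturated diketone or to the C1 alcohol. The fallback sets out from 6. Both enone C=C bonds are hydrogenated (H2, Pd/C, EtOAc) to 5,5-dimethylspiro[5.5]undecane-1,9-dione F2. Enantioselective deprotonation of the unhindered C9 ketone with lithium bis[(S)-1-phenylethyl]amide (THF, −100 °C; the antipode of the base if required), followed by trapping of the enolate with PhNTf2, should give 9 directly, where the route is rejoined; step 4 is no longer needed.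

Step 2. The para cation may be captured by solvent or acetate before the shift, the carbinol may fragment, or the methylene C2 may migrate in place of C5. The fallback sets out from 5. Oxidation with PhI(OAc)2 in MeCN/H2O captures the cation on purpose with water and gives the para-quinol (±)-4-hydroxy-4-(1-hydroxy-2,2-dimethylcyclopentyl)cyclohexa-2,5-dien-1-one F3. BF3·OEt2 (cat., CH2Cl2, −40 °C) then ionises the doubly allylic C6–OH of this 1,2-diol, and a pinacol rearrangement with migration of C5 should give 6, where the route is rejoined.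

**Further compounds**

F1 | step 12 | (3S,4R,6S,9R,10R)-4,10-dibromo-9-hydroxy-5,5,9-trimethyl-1-oxospiro[5.5]undecan-3-yl acetate | O=C1C[C@H](OC(C)=O)[C@H](Br)C(C)(C)[C@@]12CC[C@@](C)(O)[C@H](Br)C2
F2 | step 3 | 5,5-dimethylspiro[5.5]undecane-1,9-dione | O=C1CCCC(C)(C)C12CCC(=O)CC2
F3 | step 2 | (±)-4-hydroxy-4-(1-hydroxy-2,2-dimethylcyclopentyl)cyclohexa-2,5-dien-1-one | CC1(C)CCCC1(O)C1(O)C=CC(=O)C=C1
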